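## Structural features

Alopecurone G is a flavanone: benzo ring A is fused through C4a–C8a to the dihydropyranone ring C (O1, C2, C3, C4=O), and ring B (4′-hydroxy-2′-methoxyphenyl) sits on C2. Ring A is a 1,2,3,4-tetrasubstituted benzene that carries in sequence the acyl carbon C4a, the ether carbon C8a, the lavandulyl-bearing C8 and the phenolic C7; C5 and C6 are unsubstituted. There are only two stereocentres, C2 (S) and the side-chain carbon C2″ (R). They lie five bonds apart (C2–O1–C8a–C8–C1″–C2″), so neither can direct the other, and an error at either one gives a remote diastereomer that is hard to remove. C2 is fragile: it is a benzylic ether β to the C4 ketone, so base opens ring C by retro-oxa-Michael reaction to a 2′-hydroxychalcone, a free 4′-phenoxide can do the same through a para-quinone methide, and acid can ionise C2–O1 because ring B is 2′,4′-dioxygenated. The lavandulyl group is a 1,5-diene (isopropenyl plus prenyl) that rules out hydrogenation, strong acid (cationic cyclisation, also onto O7) and unselective oxidants; being homoallylic and not allylic, it cannot be brought to C8 by a Claisen rearrangement. The real difficulty is therefore to place a chiral, β-branched, unactivated alkyl group on C8, between two oxygen-bearing carbons, without disturbing C2. The key step uses this pattern directly: C5–C6–C7–C8, with oxygen on C7 and the side chain on C8, is the imprint of a 4-substituted 1-methoxy-3-silyloxybuta-1,3-diene, and C4a=C8a is the enone double bond of a preformed ring C.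

## Logic of the disconnections

20 ⇒ 19. The O7–Si and O4′–Si bonds are cut. Both phenols are carried as silyl ethers so that a single buffered fluoride treatment ends the synthesis, with no acid that could ionise C2 or cyclise the diene side chain. The skeleton is unchanged. The forward step must keep both liberated phenoxides protonated so that ring C does not open.

19 ⇒ 7 + 16. The C4a–C5 and C8–C8a bonds are cut, which removes ring A. The cut is made here because the substitution pattern of ring A then arises by construction instead of by aromatic substitution. The gain is two fragments of similar size, each with one stereocentre, joined late. The demands on the forward step are: a push–pull alkene must act as dienophile, so C4a needs a group that both activates and leaves (sulfinyl); the diene must add with its substituted terminus to C8a; the diene needs the 1E,3Z geometry; and the medium must stay free of base.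

7 ⇒ 6 ⇒ 5. The S–O bond and then the C–S bond at the α-carbon of the vinylogous ester are cut. Sulfur is added after ring C exists because that carbon is the nucleophilic position of the enol ether, and because a sulfur-free substrate keeps the asymmetric step simple. The forward steps need attack at this carbon in preference to the electron-rich ring B, and an oxidation that stops at the sulfoxide.

5 ⇒ 2 + 3. The C2–C3 and O1–C6 bonds of the pyranone are cut (hetero-Diels–Alder retron). This reduces ring C and its stereocentre to an achiral aldehyde and a commercial diene. The forward step needs Si-face selectivity on an ortho-methoxy, electron-rich aldehyde, and an acid ring closure short enough to leave C2 un-ionised.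

2 ⇒ 1. The O–Si bond is cut. The triisopropylsilyl group is chosen because it should survive trifluoroacetic acid, the sulfenyl chloride, the peracid and heat, and still fall together with the tert-butyldimethylsilyl group at the end.

16 ⇒ 15 ⇒ 14 ⇒ 12. The O–Si bond, the O–CH3 bond and then the bond between the formyl carbon and the former methyl carbon are cut. The methoxy-enone terminus is thus a methyl ketone plus one formyl carbon. The forward steps need kinetic enolisation at the methyl group (through 13), O- and not C-methylation, and a Z-selective silyl enol ether formation.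

12 ⇒ 11. The isopropylidene C=C bond is cut (Wittig retron), which turns the prenyl arm into a CH2–CHO arm. The forward step must react at the aldehyde and leave the methyl ketone alone, without base-induced aldol ring closure.

11 ⇒ 10 ⇒ 9 ⇒ 8. The two carbonyl carbons are reconnected as the trisubstituted ring alkene of a cyclohexene. 8 already has the stereocentre with an isopropenyl group, a short arm and a longer arm, and the centre never becomes α to a carbonyl on the way forward. The forward steps must oxidise the ring alkene in the presence of the isopropenyl group.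

## Other disconnections considered

Alternative 1: The cut runs through O1–C2 and C3–C4, so ring C is made last from two finished arenes. In the forward sense the salicylaldehyde A2 (2-hydroxy-3-[(2R)-lavandulyl]-4-(triisopropylsilyloxy)benzaldehyde) would be turned by HC(OMe)3 and a chiral phosphoric acid into a 4-methoxy ortho-quinone methide cation. This would take up the styrene A3 (2-methoxy-4-(triisopropylsilyloxy)styrene, one Wittig methylenation from 2) in a polar, probably stepwise [4+2] to give the 4-methoxyflavan A1. The chiral phosphate would set C2; the C4 centre is erased later by hydrolysis and oxidation.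
- In its favour: C2 and ring C arise in one catalytic, convergent step under mild acid. Because A1 has no C4 ketone, the chalcone pathway is closed during the step; on this point the alternative is the better of the two, and on convergence it is the equal of the chosen plan.
- Against it here: A2 already contains the lavandulyl group between two oxygens, so the hard problem is only moved into a starting material for which no regiocontrolled route is evident. A3 is prone to acid-induced oligomerisation. The 2-aryl benzylic ether of A1 could ionise reversibly under the catalyst and lose enantiomeric purity. Two redox operations at C4 follow in the presence of the diene side chain.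
- Comparison: in structure, the chosen plan creates the ring A pattern and the alternative presupposes it. In mechanism, both are [4+2] additions, one cationic and catalyst-controlled, the other thermal and neutral with C2 set earlier. In step economy, A3 is cheaper than 7 (one step against four), but A2 is expected to cost more than 16 and the C4 adjustment adds two steps, so no saving is expected.

Alternative 2: The cut is C1″–C2″ in the side chain. Forward, the sulfone A5 (3-(methoxymethoxy)-2-(tosylmethyl)phenol) would release an ortho-quinone methide, which is attacked by the diarylprolinol silyl ether enamine of 5-methylhex-4-enal A6. The catalyst shields one enamine face and so would set C2″, and the phenol closes the lactol A4.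
- In its favour: it attacks the awkward benzylic bond directly and guarantees the position between the two oxygens. It would set C2″ by catalysis from achiral materials in either sense, which is better than relying on the optical purity of a terpene. Enamine additions to ortho-quinone methides are well precedented, so on precedent of the key step it is also the better.
- Against it here: A4 is far from the target. The lactol carbon must become isopropenyl (methyl addition, oxidation, methylenation) through a ketone α to the new stereocentre, which can epimerise. Ring A still lacks the C4a acyl group, and ring C with C2 is not addressed at all and would fall back on a chalcone cyclisation.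
- Comparison: in structure, the alternative solves the side chain, whereas the chosen plan solves the ring A pattern and C2 and takes C2″ from the chiral pool with no epimerisable stage. In mechanism, it is proven organocatalysis against an unprecedented benzannulation. In step economy, a clearly longer linear sequence is expected.

Alternative 3: The cut is C8a–O1. Forward, the diol A8 (aryl bromide at C8a, S-configured C2 carbinol set earlier by an asymmetric aldol reaction or ketone reduction) would cyclise through its C2 hydroxyl under CuI, 1,10-phenanthroline and Cs2CO3 to the flavan-4-ol A7. Closure through the C4 hydroxyl would need a four-membered ring. Oxidation at C4 and removal of two MOM groups follow.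
- In its favour: Ullmann-type C–O coupling is known chemistry, so the key step is more reliable than the chosen one. The bond forms at an sp2 carbon with no ketone present, so C2 is as safe as in the chosen plan.
- Against it here: A8 needs a bromine flanked on both sides (lavandulylmethyl and the diol chain), which slows oxidative addition. Its arene is as hard to assemble as ring A of the target and meets the same lavandulylation problem. The C4 oxidation and the acidic MOM removal (risk to C2 and to the diene) come afterwards.
- Comparison: in structure, it again presupposes the 1,2,3,4 pattern. In mechanism, it is a robust metal-catalysed etherification against a pericyclic step that is new for this dienophile class. In step economy, arene synthesis, aldol, reduction, cyclisation, oxidation and deprotection make it the longer route.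

Key step: step 11

Remark 1 (assumption): the (S)-H8-BINOL–titanium catalyst is taken to direct the diene to the Si face of the aldehyde, by analogy with the usual facial sense of BINOL–titanium carbonyl additions; if a trial shows the opposite sense, the (R)-ligand is used.

Remark 2 (correction): the 2″R descriptor of the target corresponds to (S)-lavandulol, not to the natural (R)-alcohol, because CH2OH outranks isopropenyl whereas CH2–aryl does not, and a racemic alcohol would give both C2″ epimers; the side chain is therefore drawn from (S)-(−)-limonene, which has the required spatial arrangement (a lot of high enantiomeric purity, checked by chiral GC, is assumed).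

Remark 3 (design change): the ring B phenol is carried as a triisopropylsilyl ether instead of a methoxymethyl ether, so that no acidic deprotection is needed after the flavanone exists.

## Route

Step 1
Reactants: 1 4-hydroxy-2-methoxybenzaldehyde
Product: 2 2-methoxy-4-(triisopropylsilyloxy)benzaldehyde
Conditions: TIPSCl, imidazole, DMF, rt
Reagents that add atoms: triisopropylsilyl chloride, CC(C)[Si](Cl)(C(C)C)C(C)C
Why: Silyl ether formation on a phenol; the TIPS ether should survive TFA, the sulfenyl chloride, the peracid and heat, and leaves with the TBS group in the last step.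

Step 2
Reactants: 2 2-methoxy-4-(triisopropylsilyloxy)benzaldehyde; 3 (E)-1-methoxy-3-(trimethylsilyloxy)buta-1,3-diene
Product: 5 (2S)-2-[2-methoxy-4-(triisopropylsilyloxy)phenyl]-2,3-dihydro-4H-pyran-4-one, via Mukaiyama aldol adduct 4 (not isolated)
Conditions: Ti(OiPr)4 (20 mol %), (S)-H8-BINOL (22 mol %), 4 Å MS, PhMe, 0 °C; then TFA, CH2Cl2, 0 °C, 15 min
Reagents that add atoms: none
Why: Catalytic asymmetric hetero-Diels–Alder reaction of the Mukaiyama aldol type: the titanium–H8-BINOL complex binds the aldehyde and the C4 terminus of the diene adds to its Si face, which sets C2 (S) under catalyst control in silyl aldolate 4; TFA then closes ring C by oxa-Michael addition and loss of methanol, and the short cold acid treatment should spare the aryl TIPS ether and the benzylic C2–O bond.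

Step 3
Reactants: 5 (2S)-2-[2-methoxy-4-(triisopropylsilyloxy)phenyl]-2,3-dihydro-4H-pyran-4-one
Product: 6 (2S)-2-[2-methoxy-4-(triisopropylsilyloxy)phenyl]-5-(phenylthio)-2,3-dihydro-4H-pyran-4-one
Conditions: PhSCl (1.1 equiv), 2,6-lutidine (1.5 equiv), CH2Cl2, −78 to 0 °C
Reagents that add atoms: benzenesulfenyl chloride, ClSc1ccccc1
Why: Electrophilic α-sulfenylation of a vinylogous ester by addition–elimination: C5 is the nucleophilic carbon of the enol ether, sulfur adds there to give an oxocarbenium ion, and 2,6-lutidine removes the C5 proton; the buffer keeps HCl away from the silyl ether and from C2, and the enol ether should react faster than ring B.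

Step 4
Reactants: 6 (2S)-2-[2-methoxy-4-(triisopropylsilyloxy)phenyl]-5-(phenylthio)-2,3-dihydro-4H-pyran-4-one
Product: 7 (2S)-2-[2-methoxy-4-(triisopropylsilyloxy)phenyl]-5-(phenylsulfinyl)-2,3-dihydro-4H-pyran-4-one (sulfoxide epimers)
Conditions: mCPBA (1.0 equiv), CH2Cl2, −78 °C
Reagents that add atoms: meta-chloroperoxybenzoic acid, O=C(OO)c1cccc(Cl)c1
Why: Sulfide-to-sulfoxide oxidation with one equivalent of peracid in the cold; sulfur is far more nucleophilic than the electron-poor C5=C6 bond or the ketone, and the sulfur stereocentre is left as a mixture because it is lost in step 11.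

Step 5
Reactants: 8 (S)-(−)-limonene
Product: 9 (4S)-limonene 1,2-oxide (cis/trans mixture)
Conditions: mCPBA (1.0 equiv), CH2Cl2, 0 °C
Reagents that add atoms: meta-chloroperoxybenzoic acid, O=C(OO)c1cccc(Cl)c1
Why: Prilezhaev epoxidation; the trisubstituted ring alkene is more electron-rich than the 1,1-disubstituted isopropenyl group and should react first, and the cis/trans ratio is irrelevant because both epoxide carbons become carbonyl carbons.

Step 6
Reactants: 9 (4S)-limonene 1,2-oxide
Product: 11 (3S)-6-oxo-3-(prop-1-en-2-yl)heptanal, via limonene-1,2-diol 10 (not isolated)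
Conditions: HIO4·2H2O (1.2 equiv), THF/H2O, 0 °C to rt
Reagents that add atoms: water, O
Why: Acid-mediated epoxide hydrolysis to diol 10 followed in the same flask by periodate glycol cleavage (Malaprade reaction); the stereocentre ends β to the aldehyde and γ to the ketone and so cannot epimerise, and periodic acid should leave the isopropenyl group untouched.

Step 7
Reactants: 11 (3S)-6-oxo-3-(prop-1-en-2-yl)heptanal
Product: 12 (5S)-8-methyl-5-(prop-1-en-2-yl)non-7-en-2-one
Conditions: i-PrPPh3I (1.1 equiv), KHMDS (1.05 equiv), THF, 0 °C; then 11, −78 to 0 °C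
Reagents that add atoms: isopropyltriphenylphosphonium iodide, CC(C)[P+](c1ccccc1)(c1ccccc1)c1ccccc1.[I-]
Why: Wittig olefination with a non-stabilised ylide, which at −78 °C should add to the aldehyde much faster than to the methyl ketone; only a slight excess of ylide is used to limit enolisation and intramolecular aldol reaction, and no alkene geometry arises because the new group is isopropylidene.

Step 8
Reactants: 12 (5S)-8-methyl-5-(prop-1-en-2-yl)non-7-en-2-one
Product: 14 (6S)-9-methyl-3-oxo-6-(prop-1-en-2-yl)dec-8-enal (mainly as its enol), via lithium enolate 13 (not isolated)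
Conditions: LDA (1.1 equiv), THF, −78 °C; then HCO2CH2CF3, −78 °C; aq. HCl work-up
Reagents that add atoms: 2,2,2-trifluoroethyl formate, O=COCC(F)(F)F
Why: Kinetic deprotonation by LDA at −78 °C takes the methyl group (enolate 13), and crossed Claisen formylation with the activated formate traps it before it can equilibrate to the methylene enolate.

Step 9
Reactants: 14 (6S)-9-methyl-3-oxo-6-(prop-1-en-2-yl)dec-8-enal
Product: 15 (1E,6S)-1-methoxy-9-methyl-6-(prop-1-en-2-yl)deca-1,8-dien-3-one
Conditions: Me2SO4 (1.1 equiv), K2CO3, acetone, rt
Reagents that add atoms: dimethyl sulfate, COS(=O)(=O)OC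
Why: O-alkylation of the potassium enolate of a β-keto aldehyde by a hard methylating agent at the less hindered formyl oxygen should give the β-methoxy enone, whose push–pull alkene settles in the E form; C-methylation is the side reaction to watch.

Step 10
Reactants: 15 (1E,6S)-1-methoxy-9-methyl-6-(prop-1-en-2-yl)deca-1,8-dien-3-one
Product: 16 tert-butyl{[(1E,3Z,6R)-1-methoxy-9-methyl-6-(prop-1-en-2-yl)deca-1,3,8-trien-3-yl]oxy}dimethylsilane
Conditions: TBSOTf (1.2 equiv), Et3N (2 equiv), Et2O, 0 °C
Reagents that add atoms: tert-butyldimethylsilyl trifluoromethanesulfonate, CC(C)(C)[Si](C)(C)OS(=O)(=O)C(F)(F)F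
Why: Soft enolisation (silyl triflate with a tertiary amine) of the α′-methylene gives the 2-silyloxydiene; the preferred Z silyl enol ether, with the chain trans to the vinyl group, is the geometry that lets the diene reach the s-cis conformation (the descriptor at the stereocentre changes from S to R by priority only).

Step 11
Reactants: 7 (2S)-2-[2-methoxy-4-(triisopropylsilyloxy)phenyl]-5-(phenylsulfinyl)-2,3-dihydro-4H-pyran-4-one; 16 tert-butyl{[(1E,3Z,6R)-1-methoxy-9-methyl-6-(prop-1-en-2-yl)deca-1,3,8-trien-3-yl]oxy}dimethylsilane
Product: 19 (2S)-7-(tert-butyldimethylsilyloxy)-2-[2-methoxy-4-(triisopropylsilyloxy)phenyl]-8-[(2R)-5-methyl-2-(prop-1-en-2-yl)hex-4-en-1-yl]chroman-4-one, via sulfinyl cycloadduct 17 (not isolated), via methoxydihydrochromanone 18 (not isolated)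
Conditions: 16 (2 equiv), PhMe, 95 °C, sealed tube; then PPTS (cat.), CH2Cl2, rt
Reagents that add atoms: none
Why: Proposed new method: the sulfinyl group lowers the LUMO of the C4a=C8a vinylogous-ester bond of 7 enough for a normal-demand, suprafacial [4+2] addition of the 1-methoxy-3-silyloxydiene 16, which gives the cis-fused adduct 17 with the new bonds C4a–C5 and C8–C8a. In 17 the sulfinyl group and C8a–H are necessarily cis, so thermal syn-elimination of PhSOH restores the C4a=C8a vinylogous ester (18), and the doubly allylic C5 methoxy group then leaves together with C8–H (1,4-elimination, completed by a trace of PPTS) to give the arene 19 with the silyl group still on O7. The closest known reaction type is the Diels–Alder/elimination benzannulation of 1-alkoxy-3-silyloxydienes with α-sulfinyl or α-halo enones and with acceptor-substituted chromones; what is new is a 2,3-dihydropyran-4-one that is not benzo-fused as the dienophile. Ring A is closed by an intermolecular [4+2] cycloaddition that forms two σ bonds of a six-membered carbocycle, followed by two eliminations, and not by cyclisation of a chain. No stereocentre is created for the product: C4a, C5, C8 and C8a of 17 are transient and are erased, while C2 and C2″ are spectators. The regiochemistry needed (C8 to C8a) is secured by matched polarisation, since the substituted C4 terminus of the diene carries the largest HOMO coefficient and C8a is the β-carbon to both the carbonyl and the sulfinyl group. The direction of the sulfoxide elimination (toward C8a, not C5) is secured by the obligatory syn C8a–H and by the conjugation regained, and the C2 configuration by the absence of base, which closes the retro-oxa-Michael path to a chalcone. Any 7-phenol formed by loss of the silyl group converges on the target in step 12.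

Step 12
Reactants: 19 (2S)-7-(tert-butyldimethylsilyloxy)-2-[2-methoxy-4-(triisopropylsilyloxy)phenyl]-8-[(2R)-5-methyl-2-(prop-1-en-2-yl)hex-4-en-1-yl]chroman-4-one
Product: 20 alopecurone G, (2S)-7-hydroxy-2-(4-hydroxy-2-methoxyphenyl)-8-[(2R)-5-methyl-2-(prop-1-en-2-yl)hex-4-en-1-yl]chroman-4-one
Conditions: TBAF (2.5 equiv), AcOH (3 equiv), THF, 0 °C
Reagents that add atoms: none
Why: Fluoride-mediated cleavage of both aryl silyl ethers; acetic acid keeps the two phenols protonated so that neither the retro-oxa-Michael opening nor the para-quinone methide path can scramble C2, and no acid strong enough to cyclise the lavandulyl diene is present.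

## Compound list

1 | 4-hydroxy-2-methoxybenzaldehyde | O=Cc1ccc(O)cc1OC | starting material
2 | 2-methoxy-4-(triisopropylsilyloxy)benzaldehyde | O=Cc1ccc(O[Si](C(C)C)(C(C)C)C(C)C)cc1OC | intermediate
3 | (E)-1-methoxy-3-(trimethylsilyloxy)buta-1,3-diene | CO/C=C/C(=C)O[Si](C)(C)C | starting material
4 | (1E,5S)-1-methoxy-5-[2-methoxy-4-(triisopropylsilyloxy)phenyl]-5-(trimethylsilyloxy)pent-1-en-3-one (not isolated) | CO/C=C/C(=O)C[C@@H](c1ccc(O[Si](C(C)C)(C(C)C)C(C)C)cc1OC)O[Si](C)(C)C | intermediate
5 | (2S)-2-[2-methoxy-4-(triisopropylsilyloxy)phenyl]-2,3-dihydro-4H-pyran-4-one | O=C1C[C@@H](c2ccc(O[Si](C(C)C)(C(C)C)C(C)C)cc2OC)OC=C1 | intermediate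
6 | (2S)-2-[2-methoxy-4-(triisopropylsilyloxy)phenyl]-5-(phenylthio)-2,3-dihydro-4H-pyran-4-one | O=C1C[C@@H](c2ccc(O[Si](C(C)C)(C(C)C)C(C)C)cc2OC)OC=C1Sc1ccccc1 | intermediate
7 | (2S)-2-[2-methoxy-4-(triisopropylsilyloxy)phenyl]-5-(phenylsulfinyl)-2,3-dihydro-4H-pyran-4-one (sulfoxide epimers) | O=C1C[C@@H](c2ccc(O[Si](C(C)C)(C(C)C)C(C)C)cc2OC)OC=C1S(=O)c1ccccc1 | intermediate
8 | (S)-(−)-limonene, (4S)-1-methyl-4-(prop-1-en-2-yl)cyclohex-1-ene | C=C(C)[C@@H]1CC=C(C)CC1 | starting material
9 | (4S)-limonene 1,2-oxide, (4S)-1-methyl-4-(prop-1-en-2-yl)-7-oxabicyclo[4.1.0]heptane (cis/trans mixture) | C=C(C)[C@@H]1CC2OC2(C)CC1 | intermediate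
10 | (4S)-1-methyl-4-(prop-1-en-2-yl)cyclohexane-1,2-diol (not isolated) | C=C(C)[C@@H]1CC(O)C(C)(O)CC1 | intermediate
11 | (3S)-6-oxo-3-(prop-1-en-2-yl)heptanal | C=C(C)[C@H](CC=O)CCC(C)=O | intermediate
12 | (5S)-8-methyl-5-(prop-1-en-2-yl)non-7-en-2-one | C=C(C)[C@H](CC=C(C)C)CCC(C)=O | intermediate
13 | lithium (5S)-8-methyl-5-(prop-1-en-2-yl)nona-1,7-dien-2-olate (not isolated) | C=C(C)[C@H](CC=C(C)C)CCC(=C)O[Li] | intermediate
14 | (6S)-9-methyl-3-oxo-6-(prop-1-en-2-yl)dec-8-enal | C=C(C)[C@H](CC=C(C)C)CCC(=O)CC=O | intermediate
15 | (1E,6S)-1-methoxy-9-methyl-6-(prop-1-en-2-yl)deca-1,8-dien-3-one | C=C(C)[C@H](CC=C(C)C)CCC(=O)/C=C/OC | intermediate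
16 | tert-butyl{[(1E,3Z,6R)-1-methoxy-9-methyl-6-(prop-1-en-2-yl)deca-1,3,8-trien-3-yl]oxy}dimethylsilane | C=C(C)[C@H](CC=C(C)C)C/C=C(O[Si](C)(C)C(C)(C)C)/C=C/OC | intermediate
17 | (2S)-7-(tert-butyldimethylsilyloxy)-5-methoxy-2-[2-methoxy-4-(triisopropylsilyloxy)phenyl]-8-[(2R)-5-methyl-2-(prop-1-en-2-yl)hex-4-en-1-yl]-4a-(phenylsulfinyl)-2,3,4a,5,8,8a-hexahydro-4H-chromen-4-one (diastereomers, not isolated) | C=C(C)[C@H](CC=C(C)C)CC1C(O[Si](C)(C)C(C)(C)C)=CC(OC)C2(S(=O)c3ccccc3)C(=O)C[C@@H](c3ccc(O[Si](C(C)C)(C(C)C)C(C)C)cc3OC)OC12 | intermediate
18 | (2S)-7-(tert-butyldimethylsilyloxy)-5-methoxy-2-[2-methoxy-4-(triisopropylsilyloxy)phenyl]-8-[(2R)-5-methyl-2-(prop-1-en-2-yl)hex-4-en-1-yl]-2,3,5,8-tetrahydro-4H-chromen-4-one (diastereomers, not isolated) | C=C(C)[C@H](CC=C(C)C)CC1C(O[Si](C)(C)C(C)(C)C)=CC(OC)C2=C1O[C@H](c1ccc(O[Si](C(C)C)(C(C)C)C(C)C)cc1OC)CC2=O | intermediate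
19 | (2S)-7-(tert-butyldimethylsilyloxy)-2-[2-methoxy-4-(triisopropylsilyloxy)phenyl]-8-[(2R)-5-methyl-2-(prop-1-en-2-yl)hex-4-en-1-yl]chroman-4-one | C=C(C)[C@H](CC=C(C)C)Cc1c(O[Si](C)(C)C(C)(C)C)ccc2c1O[C@H](c1ccc(O[Si](C(C)C)(C(C)C)C(C)C)cc1OC)CC2=O | intermediate
20 | alopecurone G, (2S)-7-hydroxy-2-(4-hydroxy-2-methoxyphenyl)-8-[(2R)-5-methyl-2-(prop-1-en-2-yl)hex-4-en-1-yl]chroman-4-one | C=C(C)[C@H](CC=C(C)C)Cc1c(O)ccc2c1O[C@H](c1ccc(O)cc1OC)CC2=O | target

## Step count and least certain steps

Total: 12 steps (4 to the dienophile 7, 6 to the diene 16, 2 after the fragments meet). Longest linear sequence: 8 steps (steps 5–12, from 8).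

Step 11 (key step). What may go wrong:
- The cycloaddition onto the push–pull alkene may be slow, so that thermal decay of the diene (loss of the silyl group, oligomerisation) wins.
- The sulfoxide elimination may run toward C5 instead of C8a.
- Methanol loss may stay incomplete, or sulfenic acid may ionise the C2–O1 bond.

Within the same approach, brief mild acid treatment of 17 before heating would convert the silyl enol ether and methoxy group into the enone, which leaves C8a–H as the only hydrogen available to the sulfoxide; this converges through the free 7-phenol.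

The fallback uses known chemistry only. It sets out from 1 and comes back to the route at 20, but gives up catalytic control of C2:
- Ring B aldehyde: 1 is protected (MOMCl, i-Pr2NEt) as 2-methoxy-4-(methoxymethoxy)benzaldehyde F1.
- Ring A iodide: commercial 2,4-dihydroxyacetophenone is iodinated between its two oxygens (I2, HIO3) to 1-(2,4-dihydroxy-3-iodophenyl)ethanone F2, then protected to 1-[3-iodo-2,4-bis(methoxymethoxy)phenyl]ethanone F3.
- Side chain: commercial racemic lavandulol is resolved by lipase-mediated acylation with vinyl acetate run past half conversion. This should leave (S)-lavandulol F4 beside (R)-lavandulyl acetate F5. An Appel reaction (I2, PPh3, imidazole) gives (S)-lavandulyl iodide F6, and zinc dust with LiCl gives (S)-lavandulylzinc iodide F7.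
- Coupling: Negishi coupling of F7 with F3 (Pd(OAc)2 with a bulky biaryl dialkylphosphine) should give 1-{3-[(2R)-lavandulyl]-2,4-bis(methoxymethoxy)phenyl}ethanone F8.
- Chalcone: Claisen–Schmidt condensation of F8 with F1 (KOH, EtOH) gives the tris(methoxymethyl) chalcone F9, and brief methanolic HCl gives the trihydroxychalcone F10.
- Ring closure: intramolecular oxa-Michael addition of F10 under a cinchona-derived thiourea (a known asymmetric reaction type of moderate selectivity) closes ring C to 20. The C2 epimer, a diastereomer here, is removed by preparative HPLC.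

Step 2. What may go wrong: facial selectivity or turnover may be poor, because the ortho-methoxy group can chelate titanium and the aldehyde is electron-rich; the TFA ring closure may erode C2 by ionisation. Fallback from 2 to 5: a boron aldol reaction in place of the catalytic cycloaddition. The diisopinocampheylboron enolate of (E)-4-methoxybut-3-en-2-one (Ipc2BCl antipode chosen for Si-face addition, i-Pr2NEt) adds to 2 to give (1E,5S)-5-hydroxy-1-methoxy-5-[2-methoxy-4-(triisopropylsilyloxy)phenyl]pent-1-en-3-one F11, which brief TFA treatment cyclises to 5.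

Step 3. What may go wrong: sulfenylation of ring B may compete, or chloride addition across the enol ether may persist without elimination. Fallback from 5 to 6: halogenation followed by cross-coupling. Iodination at C5 (I2, pyridine, CH2Cl2) gives (2S)-5-iodo-2-[2-methoxy-4-(triisopropylsilyloxy)phenyl]-2,3-dihydro-4H-pyran-4-one F12, and C–S coupling with thiophenol (Pd2(dba)3 as source of zerovalent palladium, Xantphos, i-Pr2NEt, dioxane, 80 °C) gives 6.

Step 8. What may go wrong: formylation at the methylene through enolate equilibration, self-aldol reaction of 12, or deformylation of the sensitive β-keto aldehyde on work-up. Fallback from 12 to 15, bypassing 14 and step 9: a Mukaiyama-type route. Enolate 13 is trapped with TMSCl as [(5S)-8-methyl-5-(prop-1-en-2-yl)nona-1,7-dien-2-yl]oxytrimethylsilane F13. Addition to HC(OMe)3 under BF3·OEt2 at −78 °C gives (6S)-1,1-dimethoxy-9-methyl-6-(prop-1-en-2-yl)dec-8-en-3-one F14. Base-catalysed loss of methanol (cat. NaOMe, warm PhMe) gives 15.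

## Further compounds

F1 | step 11 | 2-methoxy-4-(methoxymethoxy)benzaldehyde | O=Cc1ccc(OCOC)cc1OC
F2 | step 11 | 1-(2,4-dihydroxy-3-iodophenyl)ethanone | CC(=O)c1ccc(O)c(I)c1O
F3 | step 11 | 1-[3-iodo-2,4-bis(methoxymethoxy)phenyl]ethanone | CC(=O)c1ccc(OCOC)c(I)c1OCOC
F4 | step 11 | (S)-lavandulol, (2S)-5-methyl-2-(prop-1-en-2-yl)hex-4-en-1-ol | C=C(C)[C@H](CC=C(C)C)CO
F5 | step 11 | (R)-lavandulyl acetate | C=C(C)[C@@H](CC=C(C)C)COC(C)=O
F6 | step 11 | (S)-lavandulyl iodide, (3S)-3-(iodomethyl)-2,6-dimethylhepta-1,5-diene | C=C(C)[C@H](CC=C(C)C)CI
F7 | step 11 | (S)-lavandulylzinc iodide | C=C(C)[C@H](CC=C(C)C)C[Zn]I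
F8 | step 11 | 1-{3-[(2R)-5-methyl-2-(prop-1-en-2-yl)hex-4-en-1-yl]-2,4-bis(methoxymethoxy)phenyl}ethanone | C=C(C)[C@H](CC=C(C)C)Cc1c(OCOC)ccc(C(C)=O)c1OCOC
F9 | step 11 | (E)-3-[2-methoxy-4-(methoxymethoxy)phenyl]-1-{3-[(2R)-5-methyl-2-(prop-1-en-2-yl)hex-4-en-1-yl]-2,4-bis(methoxymethoxy)phenyl}prop-2-en-1-one | C=C(C)[C@H](CC=C(C)C)Cc1c(OCOC)ccc(C(=O)/C=C/c2ccc(OCOC)cc2OC)c1OCOC
F10 | step 11 | (E)-1-{2,4-dihydroxy-3-[(2R)-5-methyl-2-(prop-1-en-2-yl)hex-4-en-1-yl]phenyl}-3-(4-hydroxy-2-methoxyphenyl)prop-2-en-1-one | C=C(C)[C@H](CC=C(C)C)Cc1c(O)ccc(C(=O)/C=C/c2ccc(O)cc2OC)c1O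
F11 | step 2 | (1E,5S)-5-hydroxy-1-methoxy-5-[2-methoxy-4-(triisopropylsilyloxy)phenyl]pent-1-en-3-one | CO/C=C/C(=O)C[C@H](O)c1ccc(O[Si](C(C)C)(C(C)C)C(C)C)cc1OC
F12 | step 3 | (2S)-5-iodo-2-[2-methoxy-4-(triisopropylsilyloxy)phenyl]-2,3-dihydro-4H-pyran-4-one | O=C1C[C@@H](c2ccc(O[Si](C(C)C)(C(C)C)C(C)C)cc2OC)OC=C1I
F13 | step 8 | [(5S)-8-methyl-5-(prop-1-en-2-yl)nona-1,7-dien-2-yl]oxytrimethylsilane | C=C(C)[C@H](CC=C(C)C)CCC(=C)O[Si](C)(C)C
F14 | step 8 | (6S)-1,1-dimethoxy-9-methyl-6-(prop-1-en-2-yl)dec-8-en-3-one | C=C(C)[C@H](CC=C(C)C)CCC(=O)CC(OC)OC
A1 | alternative 1 | (2S,4S)-4-methoxy-2-[2-methoxy-4-(triisopropylsilyloxy)phenyl]-8-[(2R)-5-methyl-2-(prop-1-en-2-yl)hex-4-en-1-yl]-7-(triisopropylsilyloxy)chromane | C=C(C)[C@H](CC=C(C)C)Cc1c(O[Si](C(C)C)(C(C)C)C(C)C)ccc2c1O[C@H](c1ccc(O[Si](C(C)C)(C(C)C)C(C)C)cc1OC)C[C@@H]2OC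
A2 | alternative 1 | 2-hydroxy-3-[(2R)-5-methyl-2-(prop-1-en-2-yl)hex-4-en-1-yl]-4-(triisopropylsilyloxy)benzaldehyde | C=C(C)[C@H](CC=C(C)C)Cc1c(O[Si](C(C)C)(C(C)C)C(C)C)ccc(C=O)c1O
A3 | alternative 1 | 2-methoxy-4-(triisopropylsilyloxy)styrene | C=Cc1ccc(O[Si](C(C)C)(C(C)C)C(C)C)cc1OC
A4 | alternative 2 | (3R)-5-(methoxymethoxy)-3-(3-methylbut-2-enyl)chroman-2-ol (anomeric mixture) | CC(C)=CC[C@@H]1Cc2c(OCOC)cccc2OC1O
A5 | alternative 2 | 3-(methoxymethoxy)-2-(tosylmethyl)phenol | COCOc1cccc(O)c1CS(=O)(=O)c1ccc(C)cc1
A6 | alternative 2 | 5-methylhex-4-enal | CC(C)=CCCC=O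
A7 | alternative 3 | (2S,4R)-7-(methoxymethoxy)-2-[2-methoxy-4-(methoxymethoxy)phenyl]-8-[(2R)-5-methyl-2-(prop-1-en-2-yl)hex-4-en-1-yl]chroman-4-ol (one C4 epimer drawn) | C=C(C)[C@H](CC=C(C)C)Cc1c(OCOC)ccc2c1O[C@H](c1ccc(OCOC)cc1OC)C[C@H]2O
A8 | alternative 3 | (1S)-3-{2-bromo-4-(methoxymethoxy)-3-[(2R)-5-methyl-2-(prop-1-en-2-yl)hex-4-en-1-yl]phenyl}-1-[2-methoxy-4-(methoxymethoxy)phenyl]propane-1,3-diol (C3 epimers) | C=C(C)[C@H](CC=C(C)C)Cc1c(OCOC)ccc(C(O)C[C@H](O)c2ccc(OCOC)cc2OC)c1Br
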